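## Compound numbering

1 – 1-(2-hydroxy-3,4-dimethoxyphenyl)ethanone
2 – N,N-dimethylformamide dimethyl acetal
3 – (E)-3-(dimethylamino)-1-(2-hydroxy-3,4-dimethoxyphenyl)prop-2-en-1-one
4 – 2-(dimethylamino)-7,8-dimethoxychroman-4-one (forms and reacts on in step 2)
5 – 7,8-dimethoxy-4H-chromen-4-one
6 – (3,4,5-trimethoxyphenyl)boronic acid
7 – (S)-7,8-dimethoxy-2-(3,4,5-trimethoxyphenyl)chroman-4-one
8 – (2S)-7,8-dimethoxy-2-(3,4,5-trimethoxyphenyl)chroman-4-ol (both C4 epimers, mainly 2,4-cis)
9 – (2S)-7,8,3',4',5'-pentamethoxyflavan, that is (S)-7,8-dimethoxy-2-(3,4,5-trimethoxyphenyl)chromane (target)

Assumption: the sense of induction of the pyridine–oxazoline ligand is taken over from its behaviour with cyclic enones, where the (S)-ligand sends the aryl group to the enone face that corresponds to a (2R)-flavanone; the (R)-ligand is therefore specified for the (2S) series.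

## Analysis of the target

The target is a flavan, a 2-aryl-3,4-dihydro-2H-chromene. Ring A is a benzene ring with methoxy groups at C7 and C8, ring C is the dihydropyran (O1, C2, C3, C4, C4a, C8a) fused to it, and ring B is a 3,4,5-trimethoxyphenyl group on C2. C2 is the only stereocentre; it is (S) and carries O1, C1' of ring B, C3 and hydrogen, so there is no second centre to relay from and no relative configuration to control. The five aryl methyl ethers are robust. The one sensitive linkage is the C2–O1 bond, a benzylic aryl alkyl ether that can ionize under forcing acid (ring B stabilises the cation) and can be cleaved by hydrogenolysis. C3 and C4 are bare methylene groups, so the stereocentre sits in a region without any functional group; this is the real difficulty, because an absolute configuration has to be set at a carbon that has no handle in the final structure. Any temporary handle brings its own racemization channel: a carbonyl at C4 allows base-induced retro-oxa-Michael ring opening, and a C3=C4 double bond allows electrocyclic opening of the 2H-chromene. The strategy rests on the C2–C1' bond between ring C and ring B together with C4: if C4 carries a carbonyl for a time, C2 becomes the flat β-carbon of a 4H-chromen-4-one, and a chiral catalyst can deliver ring B to one of its faces as an aryl nucleophile. Ring A then comes unchanged from a 2-hydroxy-3,4-dimethoxyphenyl ketone, and C4, being benzylic and activated by the 7-methoxy group, gives up its oxygen again under mild conditions.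

## Retrosynthetic reasoning

**From 9 back to 7 (no bond cut; oxygen added at C4).** The target 9 has no functional group near C2, so the first backward move puts one in. C4 is chosen because it is benzylic to ring A, and its cation is stabilised by the 7-methoxy group (para to C4a) and by O1 (ortho to C4a). A C4 alcohol, as in 8, therefore ionizes easily and the cation is captured by a hydride donor; 8 in turn comes from ketone 7 by hydride reduction. The gain is a carbonyl that makes C2 the β-position of an enone one stage further back. Forwards, the two reductions must leave C2 alone: the reduction of 7 must be fast and cold enough that base does not open ring C, and the deoxygenation of 8 must ionize C4 but not the C2–O1 bond.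

**From 7 to 5 and 6 (C2–C1' cut).** Of the bonds at the stereocentre, this one divides the molecule into two simple halves of similar size. Chromone 5 has C2 as a prochiral sp2 carbon, and boronic acid 6 is a stable, purchasable source of ring B. Cutting O1–C2 instead would lead to an oxa-Michael ring closure, which is reversible and hence a poor place to fix configuration; cutting C2–C3 offers no simple pair of partners. The forward reaction is a catalytic enantioselective conjugate arylation. It has to form the C–C bond at C2 of 5 and not at the carbonyl, choose one face of C2, and finish by protonation rather than β-hydride elimination. A cationic divalent-palladium catalyst with a chiral pyridine–oxazoline ligand is suited to this, and because it works without base, 7 is not exposed to its racemization pathway.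

**From 5 to 1 and 2 (O1–C2 and C2–C3 cut).** Chromone 5 is unsubstituted at C2 and C3, so its pyranone ring is best assembled from an ortho-hydroxyaryl methyl ketone and a one-carbon unit at the formic acid oxidation level. Ketone 1 carries all of ring A: its hydroxyl becomes O1, its 3- and 4-methoxy groups become the 8- and 7-methoxy groups, and its acetyl group supplies C4 and C3. Amide acetal 2 supplies C2. Forwards, condensation gives enaminone 3; acid then closes the ring by attack of the phenol on the β-carbon to give aminal 4, which loses its amine to give 5. No regiochemical question arises, because only one phenolic oxygen is free.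

## Alternatives that were turned down

**Alternative 1: ring A built on a chiral lactone and aromatized late.**
- Disconnection: the C8–C8a bond is cut, so that ring A is built rather than bought. This leads back to the δ-lactone A2, (6S)-3-(4-methoxy-3-oxobutyl)-6-(3,4,5-trimethoxyphenyl)tetrahydro-2H-pyran-2-one, which already holds C2 of the target as its C6.
- Forward key step: with KOtBu the ketone enolate at the methoxy-bearing carbon acylates onto the lactone carbonyl and closes the six-membered carbocycle. TsOH in the same flask dehydrates the hemiketal to the vinylogous ester A1, (2S)-8-methoxy-2-(3,4,5-trimethoxyphenyl)-2,3,4,4a,5,6-hexahydro-7H-chromen-7-one (both C4a epimers). One dehydrogenation would give the phenol A3, (S)-8-methoxy-2-(3,4,5-trimethoxyphenyl)chroman-7-ol, and O-methylation the target.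
- For: the stereocentre is made early at a simple aryl carbinol and is then carried as a plain benzylic ether with neither a β-carbonyl nor a neighbouring alkene, so neither racemization channel exists. C4 never bears oxygen, so nothing has to be removed there. Only the enolate at the methoxy-bearing carbon can close a six-membered ring, so the regiochemistry of the cyclization is sound.
- Against: a ring that compound 1 supplies ready-made with the right oxygenation is constructed atom by atom. A2 needs its own multistep asymmetric synthesis. The late dehydrogenation uses oxidizing or high-temperature conditions next to an electron-rich benzylic ether C–H at C2, and a methylation follows.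
- Comparison: on the configurational security of C2 this plan is stronger than the chosen one. The chosen route offers about half the number of steps and no oxidation in the presence of the benzylic ether.

**Alternative 2: gold hydroarylation of a chiral aryl propargyl ether.**
- Disconnection: the C4–C4a bond is cut, leading to the aryl propargyl ether A5, (S)-1,2-dimethoxy-3-{[1-(3,4,5-trimethoxyphenyl)prop-2-yn-1-yl]oxy}benzene.
- Forward key step: (JohnPhos)Au(NCMe)SbF6 (JohnPhos = 2-(di-tert-butylphosphino)biphenyl), a cationic complex of monovalent gold, activates the alkyne for 6-endo-dig attack by the arene. This closes ring C as A4, (S)-7,8-dimethoxy-2-(3,4,5-trimethoxyphenyl)-2H-chromene; hydrogenation of C3=C4 would finish the synthesis.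
- For: only one ortho position of the aryl ether is free, so the regiochemistry is unambiguous. No oxygen has to be removed from C4. The sequence is as short as the chosen one or shorter.
- Against: the stereocentre of A5 is benzylic and propargylic at once and sits on an electron-rich arene. It is prone to ionization both when the C–O bond is made by substitution and under the Lewis-acidic gold catalyst. In A4 the C2–O1 bond is allylic and benzylic, and the 2H-chromene can lose configuration by reversible oxa-6π electrocyclic ring opening. The final hydrogenation must then spare a C–O bond that is doubly activated towards hydrogenolysis.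
- Comparison: step economy is equal or slightly better here. The chosen route offers a stereocentre created in an irreversible C–C bond formation and then kept at a saturated carbon, whose one known leak (base) can be avoided by the choice of conditions.

**Alternative 3: iminium–enamine oxa-Michael/aldol cascade with a formyl group at C3 that is removed later.**
- Disconnection: O1–C2 and C3–C4 are cut together, leading to 2-hydroxy-3,4-dimethoxybenzaldehyde A6 and (E)-3-(3,4,5-trimethoxyphenyl)prop-2-enal A7.
- Forward key step: an (S)-diarylprolinol silyl ether with a nitrobenzoic acid co-catalyst converts A7 into an iminium ion. The phenol of A6 adds to its β-carbon, and the resulting enamine condenses with the aldehyde of A6, closing ring C as A8, (R)-7,8-dimethoxy-2-(3,4,5-trimethoxyphenyl)-2H-chromene-3-carbaldehyde. The (R) label arises only because the formyl-bearing C3 outranks ring B; the spatial arrangement is that of the (2S)-flavan. Decarbonylation and hydrogenation of C3=C4 would follow.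
- For: two simple aldehydes, no metal in the stereodetermining step, and ring C and C2 formed in one operation. On paper this is the shortest of all the plans, and in step count it beats the chosen route.
- Against: the configuration is fixed by an oxa-Michael addition, which is reversible at the iminium/enamine stage. The extra carbon then has to be excised from an α,β-unsaturated aldehyde by rhodium-mediated decarbonylation, stoichiometric or at high temperature, on a 2H-chromene that has the ring-opening pathway described for A4. The hydrogenolysis problem of Alternative 2 returns in the last step.
- Comparison: the chosen route is longer by two steps. In exchange its stereocentre comes from an irreversible carbopalladation, and its defunctionalization consists of two mild hydride reductions at a position (C4) that is not the stereocentre.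

Key step: step 3

## Route

**Step 1**
Reactants: 1 1-(2-hydroxy-3,4-dimethoxyphenyl)ethanone; 2 N,N-dimethylformamide dimethyl acetal
Product: 3 (E)-3-(dimethylamino)-1-(2-hydroxy-3,4-dimethoxyphenyl)prop-2-en-1-one
Conditions: 2 (1.5 equiv), toluene, 100 °C
Reagents that add atoms: none
Why: Enaminone formation by condensation of the acetyl methyl group with the amide acetal, the first half of the enaminone chromone synthesis; methanol distils off and drives the reaction, and the hydrogen-bonded phenol should stay free. The vinylogous amide is expected as the E isomer.

**Step 2**
Reactants: 3 (E)-3-(dimethylamino)-1-(2-hydroxy-3,4-dimethoxyphenyl)prop-2-en-1-one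
Product: 5 7,8-dimethoxy-4H-chromen-4-one, via 2-(dimethylamino)-7,8-dimethoxychroman-4-one 4 (not isolated)
Conditions: conc. HCl, CH2Cl2, 40 °C
Reagents that add atoms: none
Why: Acid-mediated cyclization of an ortho-hydroxyaryl enaminone: protonation makes the β-carbon an iminium carbon, the phenol adds to it (6-endo oxa-Michael) to give aminal 4, and loss of dimethylamine leaves the pyranone ring. The aryl methyl ethers are stable to hydrochloric acid at this temperature.

**Step 3**
Reactants: 5 7,8-dimethoxy-4H-chromen-4-one; 6 (3,4,5-trimethoxyphenyl)boronic acid (2 equiv)
Product: 7 (S)-7,8-dimethoxy-2-(3,4,5-trimethoxyphenyl)chroman-4-one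
Conditions: Pd(OCOCF3)2 (10 mol %), (R)-4-tert-butyl-2-(pyridin-2-yl)-4,5-dihydrooxazole (12 mol %), NH4PF6 (30 mol %), H2O (5 equiv), ClCH2CH2Cl, 60 °C, air
Reagents that add atoms: none
Why: The step is a catalytic enantioselective conjugate arylation, and the closest known reaction type is the addition of arylboronic acids to chromones and other cyclic enones under cationic divalent-palladium/pyridine–oxazoline catalysis. Transmetalation from 6 gives an aryl–palladium cation held by the N,N-ligand; the C2=C3 bond of 5 coordinates and inserts syn, so that ring B lands on C2 and palladium on C3, and the palladium enolate is protonated by water or NH4+ to release 7 while the metal stays divalent throughout. No ring is closed: the step forms one skeletal bond (C2–C1') and one stereocentre (C2). That stereocentre is set by the catalyst at the insertion, where the tert-butyl group on the oxazoline clashes with the acceptor in one of the two diastereomeric transition states, so that only one face of C2 reaches the aryl ligand; the (R)-ligand is taken so that this face leads to (2S). The step needs 1,4- rather than 1,2-addition, which the insertion mechanism provides, and protonation rather than β-hydride elimination to the flavone, which the ring of 5 secures because syn insertion leaves the C2 hydrogen anti to palladium. The 7-methoxy group, para to C4a, makes 5 a weaker acceptor than the parent chromone, which is answered by the higher catalyst loading and by two equivalents of the unhindered, readily transmetalating boronic acid. Because no base is present, the retro-oxa-Michael ring opening that racemizes flavanones should not come into play.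

**Step 4**
Reactants: 7 (S)-7,8-dimethoxy-2-(3,4,5-trimethoxyphenyl)chroman-4-one
Product: 8 (2S)-7,8-dimethoxy-2-(3,4,5-trimethoxyphenyl)chroman-4-ol (both C4 epimers, mainly the 2,4-cis (2S,4S) isomer, carried on together)
Conditions: NaBH4 (1.5 equiv), MeOH–THF (1:1), 0 °C; aq. NH4Cl
Reagents that add atoms: none
Why: Borohydride reduction of an aryl ketone; axial hydride delivery to the half-chair with the 2-aryl group equatorial should favour the 2,4-cis alcohol, but the C4 configuration is irrelevant because C4 becomes a methylene group in step 5. The low temperature and a prompt buffered quench should keep the alkoxide-induced ring opening of 7 in check, so C2 is expected to stay intact.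

**Step 5**
Reactants: 8 (2S)-7,8-dimethoxy-2-(3,4,5-trimethoxyphenyl)chroman-4-ol
Product: 9 (2S)-7,8,3',4',5'-pentamethoxyflavan
Conditions: Et3SiH (3 equiv), CF3CO2H (10 equiv), CH2Cl2, 0 °C
Reagents that add atoms: none
Why: Ionic deoxygenation (ionic hydrogenation) of a benzylic alcohol: the acid ionizes the C4–OH bond to a cation stabilised by the 7-methoxy group and O1, and the silane transfers hydride to it. With excess silane at low temperature, hydride capture should outrun elimination, arylation of a second molecule and ionization at C2, so the stereocentre is not touched.

## Compound list

1 | 1-(2-hydroxy-3,4-dimethoxyphenyl)ethanone | CC(=O)c1ccc(OC)c(OC)c1O | starting material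
2 | N,N-dimethylformamide dimethyl acetal | COC(OC)N(C)C | starting material
3 | (E)-3-(dimethylamino)-1-(2-hydroxy-3,4-dimethoxyphenyl)prop-2-en-1-one | CN(C)/C=C/C(=O)c1ccc(OC)c(OC)c1O | intermediate
4 | 2-(dimethylamino)-7,8-dimethoxychroman-4-one (racemic, not isolated) | CN(C)C1CC(=O)c2ccc(OC)c(OC)c2O1 | intermediate
5 | 7,8-dimethoxy-4H-chromen-4-one | O=c1ccoc2c1ccc(OC)c2OC | intermediate
6 | (3,4,5-trimethoxyphenyl)boronic acid | COc1cc(B(O)O)cc(OC)c1OC | starting material
7 | (S)-7,8-dimethoxy-2-(3,4,5-trimethoxyphenyl)chroman-4-one | COc1cc([C@@H]2CC(=O)c3ccc(OC)c(OC)c3O2)cc(OC)c1OC | intermediate
8 | (2S)-7,8-dimethoxy-2-(3,4,5-trimethoxyphenyl)chroman-4-ol (both C4 epimers, mainly (2S,4S)) | COc1cc([C@@H]2CC(O)c3ccc(OC)c(OC)c3O2)cc(OC)c1OC | intermediate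
9 | (2S)-7,8,3',4',5'-pentamethoxyflavan | COc1cc([C@@H]2CCc3ccc(OC)c(OC)c3O2)cc(OC)c1OC | target

## Step count and weak points

Total step count: 5. Longest linear sequence: 5 steps (1 → 3 → 5 → 7 → 8 → 9). Compounds 1, 2 and 6 are purchased, and 6 enters in step 3.

**Step 3 (key step).**
- Risk: migratory insertion into the electron-rich chromone may be slow. Protodeboronation and oxidative homocoupling of 6 could then outrun the addition and reduce the catalyst to inactive zerovalent palladium. A second possibility is insufficient discrimination between the two faces of C2.
- Fallback: kinetic resolution in place of asymmetric C–C bond formation, setting out from 1 and returning at 8.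
 - Claisen–Schmidt condensation of 1 with commercial 3,4,5-trimethoxybenzaldehyde (KOH, EtOH, room temperature) should give (E)-1-(2-hydroxy-3,4-dimethoxyphenyl)-3-(3,4,5-trimethoxyphenyl)prop-2-en-1-one F1.
 - Oxa-Michael ring closure (NaOAc, EtOH, reflux) should give racemic 7,8-dimethoxy-2-(3,4,5-trimethoxyphenyl)chroman-4-one F2.
 - Asymmetric transfer hydrogenation with RuCl[(S,S)-TsDPEN](p-cymene) (TsDPEN = N-(p-toluenesulfonyl)-1,2-diphenylethylenediamine) and HCO2H–Et3N would follow. By the usual model for aryl ketones this catalyst creates a (4S)-carbinol, and flavanone reduction is strongly cis-selective, so the (2S)-ketone is the matched, fast-reacting enantiomer. It would be converted into the (2S,4S) epimer of 8.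
 - (R)-7,8-dimethoxy-2-(3,4,5-trimethoxyphenyl)chroman-4-one F3 would remain. It is separated and can be returned to F2 by base.
 - The cost is that at most half of the material is used per pass. The route is rejoined at 8.

**Step 5.**
- Risk: the C4 cation may be captured by the electron-rich ring A of a second molecule (Friedel–Crafts dimerization) instead of by hydride. Acid-promoted ionization of the C2–O1 bond could also erode the configuration.
- Fallback: radical in place of cationic cleavage of the C4–O bond, from 8 to 9.
 - Acylation of 8 with 1,1'-thiocarbonyldiimidazole (DMAP cat., CH2Cl2, reflux) should give O-[(2S)-7,8-dimethoxy-2-(3,4,5-trimethoxyphenyl)chroman-4-yl] 1H-imidazole-1-carbothioate F4.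
 - Barton–McCombie reduction with Bu3SnH and AIBN in toluene at 90 °C would generate the benzylic C4 radical, which abstracts hydrogen to give 9 under neutral conditions.

**Step 4.**
- Risk: methoxide formed from the borohydride may open ring C of 7 by retro-oxa-Michael reaction before the carbonyl is reduced. This would lower the enantiomeric purity and divert material.
- Fallback: an acidic hydride source in place of a basic one, from 7 directly to 9. Ionic hydrogenation of the aryl ketone with excess Et3SiH in CF3CO2H (CH2Cl2, 0 °C to room temperature) passes through 8 in the flask and forms no new isolated compound. Base is avoided altogether, at the price of a longer exposure of the C2–O1 bond to acid.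

## Further compounds

F1 | step 3 | (E)-1-(2-hydroxy-3,4-dimethoxyphenyl)-3-(3,4,5-trimethoxyphenyl)prop-2-en-1-one | COc1ccc(C(=O)/C=C/c2cc(OC)c(OC)c(OC)c2)c(O)c1OC
F2 | step 3 | rac-7,8-dimethoxy-2-(3,4,5-trimethoxyphenyl)chroman-4-one | COc1cc(C2CC(=O)c3ccc(OC)c(OC)c3O2)cc(OC)c1OC
F3 | step 3 | (R)-7,8-dimethoxy-2-(3,4,5-trimethoxyphenyl)chroman-4-one | COc1cc([C@H]2CC(=O)c3ccc(OC)c(OC)c3O2)cc(OC)c1OC
F4 | step 5 | O-[(2S)-7,8-dimethoxy-2-(3,4,5-trimethoxyphenyl)chroman-4-yl] 1H-imidazole-1-carbothioate (both C4 epimers) | COc1cc([C@@H]2CC(OC(=S)n3ccnc3)c3ccc(OC)c(OC)c3O2)cc(OC)c1OC
F0 | step 4 | none | none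
A1 | alternative 1 | (2S)-8-methoxy-2-(3,4,5-trimethoxyphenyl)-2,3,4,4a,5,6-hexahydro-7H-chromen-7-one (both C4a epimers) | COc1cc([C@@H]2CCC3CCC(=O)C(OC)=C3O2)cc(OC)c1OC
A2 | alternative 1 | (6S)-3-(4-methoxy-3-oxobutyl)-6-(3,4,5-trimethoxyphenyl)tetrahydro-2H-pyran-2-one (both C3 epimers) | COCC(=O)CCC1CC[C@H](OC1=O)c1cc(OC)c(OC)c(OC)c1
A3 | alternative 1 | (S)-8-methoxy-2-(3,4,5-trimethoxyphenyl)chroman-7-ol | COc1cc([C@@H]2CCc3ccc(O)c(OC)c3O2)cc(OC)c1OC
A4 | alternative 2 | (S)-7,8-dimethoxy-2-(3,4,5-trimethoxyphenyl)-2H-chromene | COc1cc([C@@H]2C=Cc3ccc(OC)c(OC)c3O2)cc(OC)c1OC
A5 | alternative 2 | (S)-1,2-dimethoxy-3-{[1-(3,4,5-trimethoxyphenyl)prop-2-yn-1-yl]oxy}benzene | C#C[C@H](Oc1cccc(OC)c1OC)c1cc(OC)c(OC)c(OC)c1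
A6 | alternative 3 | 2-hydroxy-3,4-dimethoxybenzaldehyde | COc1ccc(C=O)c(O)c1OC
A7 | alternative 3 | (E)-3-(3,4,5-trimethoxyphenyl)prop-2-enal | COc1cc(/C=C/C=O)cc(OC)c1OC
A8 | alternative 3 | (R)-7,8-dimethoxy-2-(3,4,5-trimethoxyphenyl)-2H-chromene-3-carbaldehyde | COc1cc([C@@H]2C(C=O)=Cc3ccc(OC)c(OC)c3O2)cc(OC)c1OC
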